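## Analysis of the target

- The target 17 (C22H22O4) is an achiral bibenzyl. Rings A and B are joined by a saturated two-carbon bridge (Cα on ring A, Cβ on ring B), and ring C is attached to ring A through one methylene, C7.
- It has no stereocentre, no alkene and no ring other than the three benzenes, so the whole problem is regiochemistry on ring A.
- Ring A is numbered C1 (OMe), C2 (H), C3 (OH), C4 (H), C5 (bridge to ring B) and C6 (C7H2–ring C). The positions C5, C6 and C1 are contiguously substituted, and the benzyl group occupies the most crowded site, between the bridge and the methoxy group.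
- Electrophilic benzylation of a preformed 5-alkylresorcinol ether would have to prefer C6 over the equally activated C2 and C4, which cannot be relied on.
- The two meta oxygens of ring A must also be told apart (C1 methylated, C3 free) in a molecule that carries two further free phenols.
- The sensitive features are the three electron-rich phenols, which oxidise easily, and the 4-hydroxybenzyl unit, which can ionise towards a quinone methide. A free ring B phenol would in addition attack any enone placed on its side chain and close a chroman.
- The strategy reads ring A as a 5-alkylresorcinol. Its C4–H, ortho to the C3 oxygen only, can carry a removable ester, and its C5–C6 edge, with both carbon substituents attached, is the alkene of an α-benzyl enone.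

## Retrosynthetic reasoning

**17 to 16.** The two benzylic O–C bonds masking the phenols of rings B and C are cut. In the forward sense they fall last, so the oxidisable triphenol and the quinone-methide-prone ring C unit appear only at the end. One protecting group type serves both sites and is removed in one neutral hydrogenolysis. That step must leave the C7 diarylmethane, the bridge and the methyl ether untouched.

**16 to 14, by way of 15.** A carboxyl carbon is put back on C4. This site is chosen because it is ortho to the C3 oxygen and para to the C1 oxygen, so an ester there interacts with only one of the two hydroxyls. The forward reaction has to hydrolyse a doubly ortho-flanked ester to acid 15 and then expel the carboxyl group. The ortho hydroxyl and para methoxy donors make that expulsion easy.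

**14 to 13.** The O–CH3 bond at C1 is cut. In 13 the C3 hydroxyl is tied to the ester carbonyl by a hydrogen bond, whereas the C1 hydroxyl is free and more acidic. The two oxygens are therefore distinguished by the substrate and not by a protecting-group sequence. The forward step needs only a weak base and one equivalent of methylating agent.

**13 to 11, by way of 12.** The aromatic ring is taken back by two hydrogens to the 4,6-dioxocyclohexanecarboxylate 11. Ring A thereby becomes a carbocycle that carbonyl condensations can assemble, with every substituent fixed by bond construction. The forward reaction must dehydrogenate a cyclohexane-1,3-dione without losing the β-keto ester, which is why a mild halogenation–elimination through 12 is chosen.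

**11 to 8 and 9, by way of 10.** The ring bonds C2–C3 and C4–C5 are cut.
- This pair is chosen because it releases the symmetrical three-carbon diester 9 (C3, C4 and the ester carbon) and the enone 8. Enone 8 already contains C1, C2, C5, C6, C7 and the bridge in their final relationship.
- Any other pair of cuts would put the ester at C2 or C6, or would separate the two carbon substituents again.
- The forward reaction has to add 9 to the β-carbon of a trisubstituted enone and then close the ring from the methyl ketone side of 10.

**8 to 7 and 4.** The C5=C6 double bond is cut. An olefination with phosphonate 7 places the benzyl group on the carbonyl-bearing carbon and the chain on the other carbon without ambiguity. A crossed aldol of an unsymmetrical methyl ketone could not guarantee this. Alkene geometry need not be controlled, because both alkene carbons become sp3 and later aromatic.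

**7 to 5 and 6.** The C6–C7 bond is cut. The doubly activated methylene of 5 is alkylated with the very reactive benzylic chloride 6. Both are catalogue compounds, and ring C enters already protected.

**4 to 3, 2 and 1.** No skeletal bond is cut. Lactone 1 already holds ring B, its oxygen and the three carbons that become Cβ, Cα and C5. Opening it to amide 2 frees the phenol for benzylation (3) and sets up a reduction that stops at aldehyde 4.

## Alternatives that were turned down

**Alternative 1:** aryne three-component coupling.

*Disconnection.* Ring A is kept as a purchased arene. The bonds C5–Cα and C6–C7 are cut together, leading back to a C5–C6 aryne.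

*Forward key step.* 1-Fluoro-3-methoxy-5-[(triisopropylsilyl)oxy]benzene A2 would be lithiated between fluorine and methoxy (C6), and fluoride would leave on warming. 2-[2-(Benzyloxy)phenyl]ethylmagnesium bromide A3 would attack the aryne at C5. The C6 aryl-metal would then be trapped with 4-(benzyloxy)benzaldehyde A4 to give the racemic carbinol [4-(benzyloxy)phenyl]{2-{2-[2-(benzyloxy)phenyl]ethyl}-6-methoxy-4-[(triisopropylsilyl)oxy]phenyl}methanol A1.

*For it.*
- The polarisation of a 3-alkoxyaryne directs the nucleophile to the remote carbon and leaves the anion beside oxygen, so the regiochemistry is sound.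
- The oxygen pattern is bought differentiated.
- After A1 only desilylation and one hydrogenolysis remain, and the hydrogenolysis also removes the doubly benzylic hydroxyl.

*Against it.*
- Several basic organometallics share one flask. The lithium base and lithiated A2 compete with A3 for the aryne.
- An alkyl Grignard reagent with β-hydrogens is only a moderate aryne nucleophile.
- The excess of A3 needed would itself consume A4.
- The C6 anion is flanked by the methoxy group and the new chain, so it should add slowly and be lost to protonation.

*Comparison.* This alternative is clearly stronger in convergence and step count. The chosen route offers a ring A substitution pattern fixed by classical ionic bond formations, each of which can be checked and optimised separately. It avoids one cryogenic step on which both key bonds depend.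

**Alternative 2:** inverse-demand pyrone Diels–Alder reaction.

*Disconnection.* C5–C6 and C1–C2 are cut, splitting ring A into a four-carbon diene part (C2 to C5) and a two-carbon part (C6, C1).

*Forward key step.* Benzyl 4-(benzyloxy)-6-{2-[2-(benzyloxy)phenyl]ethyl}-2-oxo-2H-pyran-3-carboxylate A6 would combine with the ketene acetal 1-(benzyloxy)-4-(3,3-dimethoxyprop-2-en-1-yl)benzene A7. The bridged lactone would undergo decarboxylative cycloreversion, and elimination of one methoxy group would give benzyl 6-(benzyloxy)-3-[4-(benzyloxy)benzyl]-4-{2-[2-(benzyloxy)phenyl]ethyl}-2-methoxybenzoate A5.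

*For it.*
- The ring arrives at the aromatic oxidation level.
- The methyl ether comes from A7 and the free oxygen from A6, so neither a dehydrogenation nor a selective methylation is needed.
- The polar matching of the partners fixes the orientation.
- All four benzyl groups fall in one hydrogenolysis before a final decarboxylation.

*Against it.*
- The 4-benzyloxy group of A6 is a vinylogous donor that weakens the electron-poor diene.
- The C5–C6 bond must form between two substituted termini.
- A7 is labile to hydrolysis and can move its double bond into conjugation with ring C by a proton shift, which removes the dienophile.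
- A6 needs a multistep preparation with its own O-alkylation regiochemistry.

*Comparison.* The alternative is stronger in oxidation-state economy and in built-in oxygen differentiation. The chosen route gives instead a five-step entry from four cheap catalogue compounds, robust intermediates, and a ring closure driven by formation of a stabilised anion.

**Alternative 3:** Danheiser benzannulation.

*Disconnection.* C2–C3, C1–C6 and C3–C4 are cut. A cyclobutenone supplies C3, C4, C5 and C6, and an alkyne supplies C1 and C2.

*Forward key step.* 2-[4-(Benzyloxy)benzyl]-3-{2-[2-(benzyloxy)phenyl]ethyl}cyclobut-2-en-1-one A9 would be heated with methoxyethyne A10. The cascade runs through ring opening to a vinylketene, [2+2] addition, a second ring opening and a six-electron closure. It would give 4-[4-(benzyloxy)benzyl]-3-{2-[2-(benzyloxy)phenyl]ethyl}-5-methoxyphenol A8, which is the same compound as 16.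

*For it.*
- One step makes ring A with the C3 phenol free and the C1 oxygen methylated.
- No temporary ester is needed, and the product is a single hydrogenolysis away from 17.
- The end game is four steps shorter than in the chosen route.

*Against it.*
- The difficulty moves into A9. The usual access is a ketene [2+2] addition to 1-(benzyloxy)-2-{5-[4-(benzyloxy)phenyl]pent-3-yn-1-yl}benzene A11 followed by reductive dehalogenation.
- That addition has no bias between two alkyne termini that both carry a primary CH2 group. It should therefore also deliver the isomer with the C5 and C6 substituents exchanged, which would be hard to separate.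
- A10 is highly volatile, prone to polymerise and not a routine catalogue item. It would have to be used in excess in a sealed vessel.

*Comparison.* The alternative is superior after its key step. The chosen route instead places the two carbon substituents unambiguously through the olefination that makes 8, and it uses only stable, easily handled reagents.

Key step: step 6

## Route

Remark: the target has no stereocentre and no alkene, so its SMILES needs no descriptor. The stereocentres of 7, 10, 11 and 12 are transient and are carried as mixtures.

Step 1
Reactants: 1 3,4-dihydro-2H-chromen-2-one (dihydrocoumarin)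
Product: 2 3-(2-hydroxyphenyl)-N-methoxy-N-methylpropanamide
Conditions: MeNH(OMe)·HCl (1.5 equiv), i-PrMgCl (3.0 equiv), THF, −20 °C; then 1, −20 → 0 °C; aq. NH4Cl
Reagents that add atoms: N,O-dimethylhydroxylamine hydrochloride, CNOC.Cl
Why: Aminolysis of the lactone by the preformed chloromagnesium amide (Weinreb amide synthesis). The aryl ester is strongly activated, and the departing phenoxide stays as its magnesium salt until work-up, so the ring cannot close again.

Step 2
Reactants: 2 3-(2-hydroxyphenyl)-N-methoxy-N-methylpropanamide
Product: 3 3-[2-(benzyloxy)phenyl]-N-methoxy-N-methylpropanamide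
Conditions: BnBr (1.1 equiv), K2CO3 (1.5 equiv), DMF, rt
Reagents that add atoms: benzyl bromide, BrCc1ccccc1
Why: Williamson ether synthesis at the only acidic site. The benzyl ether is needed because a free ring B phenol would later add to the enone of 8 and close a chroman, and it survives every basic and oxidative step up to step 10.

Step 3
Reactants: 3 3-[2-(benzyloxy)phenyl]-N-methoxy-N-methylpropanamide
Product: 4 3-[2-(benzyloxy)phenyl]propanal
Conditions: i-Bu2AlH (1.2 equiv), THF, −78 °C; aq. potassium sodium tartrate
Reagents that add atoms: none
Why: Hydride addition to a Weinreb amide gives a chelated aluminium hemiaminal that collapses only on aqueous work-up, so the reduction should stop at the aldehyde. Compound 4 is enolisable and is used soon after isolation.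

Step 4
Reactants: 5 diethyl (2-oxopropyl)phosphonate; 6 4-(benzyloxy)benzyl chloride
Product: 7 diethyl {1-[4-(benzyloxy)phenyl]-3-oxobutan-2-yl}phosphonate (racemic)
Conditions: 5 (1.2 equiv), NaH (1.1 equiv), THF–DMF, 0 °C; then 6, 0 → 50 °C
Reagents that add atoms: none
Why: SN2 C-alkylation of the stabilised β-ketophosphonate anion with a very reactive para-alkoxybenzyl chloride forms C6–C7. The slight excess of 5 and the lower acidity and greater bulk of 7 hold back a second alkylation. The new stereocentre is racemic and disappears in step 5.

Step 5
Reactants: 7 diethyl {1-[4-(benzyloxy)phenyl]-3-oxobutan-2-yl}phosphonate; 4 3-[2-(benzyloxy)phenyl]propanal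
Product: 8 (E)-3-[4-(benzyloxy)benzyl]-6-[2-(benzyloxy)phenyl]hex-3-en-2-one
Conditions: 7 (1.05 equiv), NaH (1.0 equiv), THF, 0 °C; then 4, 0 °C → rt
Reagents that add atoms: none
Why: Horner–Wadsworth–Emmons olefination with an α-substituted β-ketophosphonate forms C5=C6 and puts the benzyl group and the chain on adjacent carbons without ambiguity. The E isomer (acetyl trans to the chain) should prevail through the less crowded oxaphosphetane. Any Z isomer converges on the same adduct in step 6, so no separation is needed.

Step 6
Reactants: 8 (E)-3-[4-(benzyloxy)benzyl]-6-[2-(benzyloxy)phenyl]hex-3-en-2-one; 9 dimethyl malonate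
Product: 11 methyl 3-[4-(benzyloxy)benzyl]-2-{2-[2-(benzyloxy)phenyl]ethyl}-4,6-dioxocyclohexane-1-carboxylate (mixture of diastereomers), via open-chain keto diester 10 (not isolated)
Conditions: 9 (1.5 equiv), NaOMe (1.5 equiv), MeOH, reflux; then cold 1 M HCl
Reagents that add atoms: none
Why: Sodium dimethyl malonate adds reversibly in 1,4-fashion to the β-carbon of 8 (C4–C5 bond) and proton exchange in MeOH gives keto diester 10, whose methyl-side enolate (C2) then attacks one ester carbonyl (C2–C3 bond) with loss of methoxide in a Dieckmann-type Claisen acylation. The closest known reaction type is the malonate–enone Michael–Claisen annulation that turns alk-3-en-2-ones, α-alkylated ones included, into 4,6-dioxocyclohexanecarboxylates (dihydro-β-resorcylates). The single ring closes in a 6-(enolendo)-exo-trig mode, which is favoured. The steps before closure are reversible, and the sequence is pulled forward because 11 is deprotonated at once to its vinylogous carboxylate anion, which is why at least one full equivalent of base is used. The regioselectivity needed is closure through C2 and not C6: the C6 enolate could only form a four-membered ring, so the substrate leaves one productive path and thereby fixes the ester at C4. Preference for 1,4- over 1,2-attack follows from the soft stabilised nucleophile and the reversibility of carbonyl addition, and either alkene geometry of 8 gives the same adduct. C4, C5 and C6 become stereocentres with no controlling element beyond base-mediated equilibration at C4 and C6 towards the all-equatorial isomer, which does not matter because all three are flattened in step 7. The benzyl ethers are inert to methoxide.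

Step 7
Reactants: 11 methyl 3-[4-(benzyloxy)benzyl]-2-{2-[2-(benzyloxy)phenyl]ethyl}-4,6-dioxocyclohexane-1-carboxylate
Product: 13 methyl 3-[4-(benzyloxy)benzyl]-2-{2-[2-(benzyloxy)phenyl]ethyl}-4,6-dihydroxybenzoate, via α-iodo keto ester 12 (not isolated)
Conditions: I2 (0.2 equiv), DMSO, 80 °C
Reagents that add atoms: none
Why: Iodine-catalysed oxidative aromatisation of a cyclohexane-1,3-dione with DMSO as terminal oxidant, a known way from dihydro-β-resorcylates to β-resorcylates. An enol of 11 is iodinated (drawn at C4 as 12; iodination at C6 leads to the same arene), HI is lost across the bond to C5, tautomerisation gives 13, and DMSO returns HI to I2. The medium never becomes strongly acidic, so the methyl ester and the benzyl ethers should remain, and the three sp3 stereocentres vanish.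

Step 8
Reactants: 13 methyl 3-[4-(benzyloxy)benzyl]-2-{2-[2-(benzyloxy)phenyl]ethyl}-4,6-dihydroxybenzoate
Product: 14 methyl 3-[4-(benzyloxy)benzyl]-2-{2-[2-(benzyloxy)phenyl]ethyl}-6-hydroxy-4-methoxybenzoate
Conditions: MeI (1.1 equiv), K2CO3 (1.2 equiv), acetone, rt → 40 °C
Reagents that add atoms: iodomethane, CI
Why: Williamson-type O-methylation under weak base. The C3 hydroxyl (6-OH of the benzoate) is held in a six-membered hydrogen bond to the ester carbonyl and is less acidic and less nucleophilic. The C1 hydroxyl (4-OH, para to the ester) is ionised and methylated, a selectivity well known for 2,4-dihydroxybenzoates.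

Step 9
Reactants: 14 methyl 3-[4-(benzyloxy)benzyl]-2-{2-[2-(benzyloxy)phenyl]ethyl}-6-hydroxy-4-methoxybenzoate
Product: 16 4-[4-(benzyloxy)benzyl]-3-{2-[2-(benzyloxy)phenyl]ethyl}-5-methoxyphenol, via free benzoic acid 15 (not isolated)
Conditions: KOH (10 equiv), ethylene glycol–H2O, 120 °C; 2 M HCl; toluene, reflux
Reagents that add atoms: none
Why: Forcing alkaline hydrolysis (BAc2) of the doubly ortho-flanked ester, followed by protodecarboxylation of the salicylic-type acid 15. Ipso-protonation at C4 is favoured by the ortho hydroxyl and para methoxy donors and by relief of crowding, as known for 6-alkyl-β-resorcylic acids. Aryl benzyl and aryl methyl ethers are inert to hot hydroxide.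

Step 10
Reactants: 16 4-[4-(benzyloxy)benzyl]-3-{2-[2-(benzyloxy)phenyl]ethyl}-5-methoxyphenol
Product: 17 4-(4-hydroxybenzyl)-3-[2-(2-hydroxyphenyl)ethyl]-5-methoxyphenol (target, CNP0289131.0)
Conditions: H2 (1 atm), Pd/C (10 wt% Pd), EtOAc–MeOH, rt
Reagents that add atoms: none
Why: Catalytic hydrogenolysis of both aryl benzyl ethers under neutral conditions. The diarylmethane and bibenzyl C–C bonds and the aryl methyl ether are not touched, and the sensitive triphenol is released only in the last step.

## Compound list

1 | 3,4-dihydro-2H-chromen-2-one (dihydrocoumarin) | O=C1CCc2ccccc2O1 | starting material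
2 | 3-(2-hydroxyphenyl)-N-methoxy-N-methylpropanamide | CON(C)C(=O)CCc1ccccc1O | intermediate
3 | 3-[2-(benzyloxy)phenyl]-N-methoxy-N-methylpropanamide | CON(C)C(=O)CCc1ccccc1OCc1ccccc1 | intermediate
4 | 3-[2-(benzyloxy)phenyl]propanal | O=CCCc1ccccc1OCc1ccccc1 | intermediate
5 | diethyl (2-oxopropyl)phosphonate | CCOP(=O)(CC(C)=O)OCC | starting material
6 | 4-(benzyloxy)benzyl chloride | ClCc1ccc(OCc2ccccc2)cc1 | starting material
7 | diethyl {1-[4-(benzyloxy)phenyl]-3-oxobutan-2-yl}phosphonate (racemic) | CCOP(=O)(OCC)C(Cc1ccc(OCc2ccccc2)cc1)C(C)=O | intermediate
8 | (E)-3-[4-(benzyloxy)benzyl]-6-[2-(benzyloxy)phenyl]hex-3-en-2-one | CC(=O)/C(Cc1ccc(OCc2ccccc2)cc1)=C/CCc1ccccc1OCc1ccccc1 | intermediate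
9 | dimethyl malonate | COC(=O)CC(=O)OC | starting material
10 | dimethyl 2-{4-[4-(benzyloxy)benzyl]-1-[2-(benzyloxy)phenyl]-5-oxohexan-3-yl}malonate (mixture of diastereomers, not isolated) | COC(=O)C(C(=O)OC)C(CCc1ccccc1OCc1ccccc1)C(Cc1ccc(OCc2ccccc2)cc1)C(C)=O | intermediate
11 | methyl 3-[4-(benzyloxy)benzyl]-2-{2-[2-(benzyloxy)phenyl]ethyl}-4,6-dioxocyclohexane-1-carboxylate (mixture of diastereomers) | COC(=O)C1C(CCc2ccccc2OCc2ccccc2)C(Cc2ccc(OCc3ccccc3)cc2)C(=O)CC1=O | intermediate
12 | methyl 3-[4-(benzyloxy)benzyl]-2-{2-[2-(benzyloxy)phenyl]ethyl}-1-iodo-4,6-dioxocyclohexane-1-carboxylate (mixture of diastereomers, not isolated) | COC(=O)C1(I)C(CCc2ccccc2OCc2ccccc2)C(Cc2ccc(OCc3ccccc3)cc2)C(=O)CC1=O | intermediate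
13 | methyl 3-[4-(benzyloxy)benzyl]-2-{2-[2-(benzyloxy)phenyl]ethyl}-4,6-dihydroxybenzoate | COC(=O)c1c(O)cc(O)c(Cc2ccc(OCc3ccccc3)cc2)c1CCc1ccccc1OCc1ccccc1 | intermediate
14 | methyl 3-[4-(benzyloxy)benzyl]-2-{2-[2-(benzyloxy)phenyl]ethyl}-6-hydroxy-4-methoxybenzoate | COC(=O)c1c(O)cc(OC)c(Cc2ccc(OCc3ccccc3)cc2)c1CCc1ccccc1OCc1ccccc1 | intermediate
15 | 3-[4-(benzyloxy)benzyl]-2-{2-[2-(benzyloxy)phenyl]ethyl}-6-hydroxy-4-methoxybenzoic acid (not isolated) | OC(=O)c1c(O)cc(OC)c(Cc2ccc(OCc3ccccc3)cc2)c1CCc1ccccc1OCc1ccccc1 | intermediate
16 | 4-[4-(benzyloxy)benzyl]-3-{2-[2-(benzyloxy)phenyl]ethyl}-5-methoxyphenol | COc1cc(O)cc(CCc2ccccc2OCc2ccccc2)c1Cc1ccc(OCc2ccccc2)cc1 | intermediate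
17 | 4-(4-hydroxybenzyl)-3-[2-(2-hydroxyphenyl)ethyl]-5-methoxyphenol | COc1cc(O)cc(CCc2ccccc2O)c1Cc1ccc(O)cc1 | target

## Step count and least certain steps

Total step count: 10. Longest linear sequence: 9 (steps 1 to 3 and 5 to 10). Step 4 lies on the short branch.

**Step 6 (key step).**

*Risk.* The conjugate addition is most likely to be sluggish. The acceptor is a trisubstituted enone whose α-benzyl and β-alkyl groups shield C5 and lead to a crowded enolate. Retro-Michael reaction, γ-deprotonation with deconjugation, and self-condensation through the methyl ketone can then compete before the Claisen closure drains the equilibrium.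

*Fallback.* The Michael bond is moved from C4–C5 to C5–C6, so that a much stronger acceptor is used.
- (E)-4-[4-(benzyloxy)phenyl]but-3-en-2-one F1 is one Claisen–Schmidt condensation away from commercial materials. It undergoes 1,4-hydrosilylation (Et3SiH, RhCl(PPh3)3 cat.) to the regiodefined enol ether (Z)-({4-[4-(benzyloxy)phenyl]but-2-en-2-yl}oxy)triethylsilane F2.
- Separately, 4 and 9 are joined by Knoevenagel condensation (piperidine and AcOH cat., toluene, removal of water) to dimethyl 2-{3-[2-(benzyloxy)phenyl]propylidene}malonate F3.
- Mukaiyama–Michael addition of F2 to F3 (Sc(OTf)3 cat., CH2Cl2, low temperature) gives 10, now isolated, and NaOMe in MeOH closes it.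
- The fallback sets out from 4 and 9 and returns to the route at 11.

**Step 5.**

*Risk.* The α-branched phosphonate anion may add slowly to the aldehyde. This leaves time for proton transfer from the enolisable aldehyde and for its self-aldol condensation.

*Fallback.* The olefination is replaced by a directed aldol and dehydration.
- The silyl enol ether F2 described above, made from F1, is combined with 4 in a Mukaiyama aldol reaction (BF3·OEt2, CH2Cl2, −78 °C). This gives 3-[4-(benzyloxy)benzyl]-6-[2-(benzyloxy)phenyl]-4-hydroxyhexan-2-one F4 as a mixture of diastereomers.
- Acid-catalysed dehydration (TsOH cat., toluene, 80 °C) then gives the enone.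
- The fallback sets out from 4, makes steps 4 and 5 unnecessary, and returns at 8.

**Step 7.**

*Risk.* Ring iodination of the very electron-rich product at C2 may tie up the catalytic iodine and stall turnover. Dealkylative loss of the β-keto ester before aromatisation would also remove the group that directs step 8.

*Fallback.* The C1 oxygen is fixed before the ring is oxidised.
- Compound 11 is heated with I2 (1.1 equiv) in MeOH. The acid released converts the vinylogous acid into methyl 3-[4-(benzyloxy)benzyl]-2-{2-[2-(benzyloxy)phenyl]ethyl}-4-methoxy-6-oxocyclohex-4-ene-1-carboxylate F5.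
- F5 is then iodinated and loses HI. This is the known iodine–methanol aromatisation of cyclohexenones and 1,3-diones to aryl methyl ethers.
- The chelated C3 oxygen stays free and the free resorcylate is never exposed.
- The fallback sets out from 11, skips 13 and step 8, and returns at 14.

**Step 9.**

*Risk.* Hydrolysis may remain incomplete, because the ester carbonyl is flanked by two ortho substituents and is further deactivated by the neighbouring phenoxide.

*Fallback.* The alkyl–oxygen bond is broken instead of the acyl–oxygen bond, so crowding at the carbonyl no longer matters.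
- LiI in refluxing pyridine removes the ester methyl group by SN2 attack.
- Acidification gives 15, which is decarboxylated by heating in toluene or DMF.
- The fallback sets out from 14 and returns at 16. It makes no compound outside the list (F0).

## Further compounds

F1 | step 6 | (E)-4-[4-(benzyloxy)phenyl]but-3-en-2-one | CC(=O)/C=C/c1ccc(OCc2ccccc2)cc1
F2 | step 6 | (Z)-({4-[4-(benzyloxy)phenyl]but-2-en-2-yl}oxy)triethylsilane | C/C(O[Si](CC)(CC)CC)=C/Cc1ccc(OCc2ccccc2)cc1
F3 | step 6 | dimethyl 2-{3-[2-(benzyloxy)phenyl]propylidene}malonate | COC(=O)C(=CCCc1ccccc1OCc1ccccc1)C(=O)OC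
F4 | step 5 | 3-[4-(benzyloxy)benzyl]-6-[2-(benzyloxy)phenyl]-4-hydroxyhexan-2-one (mixture of diastereomers) | CC(=O)C(Cc1ccc(OCc2ccccc2)cc1)C(O)CCc1ccccc1OCc1ccccc1
F5 | step 7 | methyl 3-[4-(benzyloxy)benzyl]-2-{2-[2-(benzyloxy)phenyl]ethyl}-4-methoxy-6-oxocyclohex-4-ene-1-carboxylate (mixture of diastereomers) | COC(=O)C1C(CCc2ccccc2OCc2ccccc2)C(Cc2ccc(OCc3ccccc3)cc2)C(OC)=CC1=O
F0 | step 9 | none | none
A1 | alternative 1 | [4-(benzyloxy)phenyl]{2-{2-[2-(benzyloxy)phenyl]ethyl}-6-methoxy-4-[(triisopropylsilyl)oxy]phenyl}methanol (racemic) | COc1cc(O[Si](C(C)C)(C(C)C)C(C)C)cc(CCc2ccccc2OCc2ccccc2)c1C(O)c1ccc(OCc2ccccc2)cc1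
A2 | alternative 1 | 1-fluoro-3-methoxy-5-[(triisopropylsilyl)oxy]benzene | COc1cc(F)cc(O[Si](C(C)C)(C(C)C)C(C)C)c1
A3 | alternative 1 | 2-[2-(benzyloxy)phenyl]ethylmagnesium bromide | Br[Mg]CCc1ccccc1OCc1ccccc1
A4 | alternative 1 | 4-(benzyloxy)benzaldehyde | O=Cc1ccc(OCc2ccccc2)cc1
A5 | alternative 2 | benzyl 6-(benzyloxy)-3-[4-(benzyloxy)benzyl]-4-{2-[2-(benzyloxy)phenyl]ethyl}-2-methoxybenzoate | COc1c(C(=O)OCc2ccccc2)c(OCc2ccccc2)cc(CCc2ccccc2OCc2ccccc2)c1Cc1ccc(OCc2ccccc2)cc1
A6 | alternative 2 | benzyl 4-(benzyloxy)-6-{2-[2-(benzyloxy)phenyl]ethyl}-2-oxo-2H-pyran-3-carboxylate | O=C(OCc1ccccc1)c1c(OCc2ccccc2)cc(CCc2ccccc2OCc2ccccc2)oc1=O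
A7 | alternative 2 | 1-(benzyloxy)-4-(3,3-dimethoxyprop-2-en-1-yl)benzene | COC(OC)=CCc1ccc(OCc2ccccc2)cc1
A8 | alternative 3 | 4-[4-(benzyloxy)benzyl]-3-{2-[2-(benzyloxy)phenyl]ethyl}-5-methoxyphenol (identical with 16) | COc1cc(O)cc(CCc2ccccc2OCc2ccccc2)c1Cc1ccc(OCc2ccccc2)cc1
A9 | alternative 3 | 2-[4-(benzyloxy)benzyl]-3-{2-[2-(benzyloxy)phenyl]ethyl}cyclobut-2-en-1-one | O=C1CC(CCc2ccccc2OCc2ccccc2)=C1Cc1ccc(OCc2ccccc2)cc1
A10 | alternative 3 | methoxyethyne | COC#C
A11 | alternative 3 | 1-(benzyloxy)-2-{5-[4-(benzyloxy)phenyl]pent-3-yn-1-yl}benzene | c1ccccc1COc1ccccc1CCC#CCc1ccc(OCc2ccccc2)cc1
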